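## Structural features

The target is a benzophenone: two benzene rings, ring A and ring B, joined only through one carbonyl carbon. There is no further ring and no stereocentre, so no question of neighbouring stereocentres arises. Ring A carries the carbonyl at C1, OH at C2, Cl at C3, OMe at C4 and C6, and one hydrogen at C5. Ring B carries the carbonyl at C1', CH3 at C2', OH at C4' and OMe at C6'. All four positions ortho to the ketone (C2, C6, C2', C6') are substituted, so the ketone is tetra-ortho-substituted and both rings are twisted out of the carbonyl plane. Fragile points are the two free phenols (oxidation), the aryl C–Cl bond (hydrogenolysis, strongly reducing metals), the methyl ethers at C6 and C6' next to the carbonyl (Lewis-acid demethylation) and the nucleophilic C5–H between two methoxy groups (electrophiles). The real difficulty is twofold: putting Cl and the aroyl group on the two different carbons ortho to the ring A hydroxyl, and making a ketone that is crowded on both sides. The key step exploits the C2' methyl of ring B lying ortho to the carbonyl: without it, C2'–H is the only hydrogen ortho to the ketone on either ring, so the ketone can direct a metal to that one C–H bond and the fourth ortho substituent is added last.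

## Logic of the disconnections

**11 ⇒ 10.** The two phenolic O–acyl bonds (at the C2 oxygen of ring A and the C4' oxygen of ring B) are cut. Both phenols must be masked during the metal-catalysed step, and two aryl pivalates come off together in one methanolysis. Nothing is gained in skeleton, but this is the only operation after the key step. The forward step must spare the aryl chloride and the methyl ethers, which mild methoxide does.

**10 ⇒ 8 + 9.** The C2'–CH3 bond of ring B is cut. This removes the fourth ortho substituent, turning a tetra-ortho ketone into a tri-ortho ketone whose ring B derives from a purchasable benzoic acid. The forward step must methylate one C–H bond only. That is secured because C2'–H is the sole ortho hydrogen of 8 and the ketone is the strongest donor present. The demand is that cyclometalation still proceeds at a crowded diaryl ketone.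

**8 ⇒ 7.** The O–acyl bond at the C2 oxygen is cut. A free C2 hydroxyl would bind iridium together with the ketone oxygen in a six-membered O,O-chelate and take the directing group out of play, so it is esterified. The forward step has to acylate a phenol that is flanked by Cl and the aroyl group and is hydrogen-bonded to the ketone.

**7 ⇒ 6.** The ring A C1–C(=O) bond is cut and the acyl group is returned to the C2 oxygen (retro-Fries). The acyl group is thereby tied to the one oxygen whose only free ortho carbon is C1, so ortho delivery decides where ring A is acylated. The ketone becomes an ester, made by a routine coupling. The forward step must migrate ortho and not para (to C5), and its Lewis acid must spare the methyl ethers and the ring B pivalate.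

**6 ⇒ 2 + 4 (through 5).** The ester C–O bond is cut, giving one simple phenol and one simple benzoic acid. The forward step is an acylation of a moderately hindered phenol, which calls for activation of 4 as 5.

**4 ⇒ 3.** The O–pivaloyl bond on ring B is cut. Putting the pivalate on at the acid stage lets ring B carry one protecting group through ester formation, Fries step and key step. An acetate would have to survive the Lewis acid and then be exchanged; the pivalate avoids both. The forward step must acylate the phenol in the presence of the carboxylic acid.

**2 ⇒ 1.** The C–Cl bond ortho to the hydroxyl is cut. Chlorine is introduced first, on a cheap symmetric phenol whose two ortho positions are equivalent. It then blocks one ortho carbon, leaving the Fries step a single ortho site. The forward step must favour ortho over para chlorination and stop at the monochloride.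

## Other disconnections considered

**Alternative 1:** The cut runs through ring A: C1–C2, C5–C6 and C2–C3 are disconnected. That gives the four-carbon cyclobutenone A2 and the ynol ether A3, which already carries ring B, with its methyl, as a silyl-protected carbinol.
- Forward step: heating A2 with A3 should trigger a four-electron ring opening, a [2+2] addition to the electron-rich alkyne, a second four-electron opening and a six-electron closure, then tautomerisation to phenol A1 with OH, Cl and both OMe groups of ring A in place.
- In favour: every substituent of ring A is fixed by the connectivity of A2 and A3. Neither the chlorination regiochemistry of step 1 nor the ortho/para question of step 4 exists, and on this point the alternative is better than the chosen plan. It needs no metal and is equally convergent.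
- Against: neither A2 nor A3 is purchasable and both are sensitive (an α-chloro cyclobutenone; an ynol ether beside a benzylic silyl ether). Each needs several steps, and A3 requires a separately built, fully substituted ring B.
- After A1 three operations remain: desilylation, oxidation of a very hindered diaryl carbinol next to a free electron-rich phenol, and MOM removal. The carbinol stereocentre of A1 is made only to be destroyed.
- Comparison: on structure, both plans postpone the full crowding of the ketone, A1 by keeping the bridging carbon tetrahedral, the chosen plan by adding the last ortho group at the end. On mechanism, a thermal pericyclic cascade stands against a chelation-controlled C–H activation, each with one possible regiochemical outcome. On step economy the chosen plan, seven steps from purchasable compounds, should be clearly shorter.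

**Alternative 2:** The cut is the C1–C2 bond of ring A, opening ring A into the triketo ester chain of A5 attached to a complete, methyl-bearing ring B.
- Forward step: base should make the methylene beside the aryl ketone of A5 attack the ester carbonyl (Claisen condensation), closing ring A as the trihydroxybenzophenone A4.
- In favour: the route is biomimetic and metal-free, and the crowded ketone arises without any arene acylation. The ring-forming step has no regiochemical question because the new ring of A4 is symmetric. On these points it is equal to or better than the chosen plan.
- Against: A5 is a poly-β-carbonyl compound that must be made by acylating a polyanion with a di-ortho-substituted benzoate. It can also close by aldol paths.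
- A4 still lacks everything that makes ring A difficult. Two of its three hydroxyls must be methylated selectively, and chlorine must then be placed at C3 rather than C5 on an advanced intermediate whose ring B is itself activated. The benzyl ether must finally be removed without losing the aryl chloride.
- Comparison: the chlorination selectivity that the chosen plan settles in step 1 on a cheap phenol returns late and in a harder form. The step count (chain assembly, cyclisation, methylation, chlorination, debenzylation) should exceed that of the chosen plan.

**Alternative 3:** The cut runs through ring B: C1'–C6' and C2'–C3' are disconnected, giving the ring A ynone A7 and the electron-rich diene A8.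
- Forward step: a (4+2) cycloaddition in which the nucleophilic CH2 terminus of A8 bonds to the methyl-bearing alkyne carbon of A7, followed by aromatisation through elimination and desilylation, should give A6, the MOM ether of 11.
- In favour: the polarity of both partners fixes the ring B pattern, with the methyl, the free C4' hydroxyl and the C6' methoxy group all placed in one step. No precious metal is used and only one deprotection follows. In operations after the key step it is equal to the chosen plan, and in freedom from a crowded C–H activation it is better.
- Against: A7 still requires ring A to be acylated at C1, the same regiochemical task that step 4 solves. The ynone cannot pass through Lewis-acid conditions, and the C2 oxygen must be protected beforehand because a free ortho hydroxyl would add to the ynone.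
- The β-methyl ynone, attached to a twisted di-ortho-substituted aryl group, should be a sluggish dienophile. A8 is moisture-sensitive and may react stepwise by a Mukaiyama–Michael path.
- Comparison: on structure, both plans complete ring B last at C2'. On mechanism, a polarity-controlled cycloaddition stands against a directed C–H activation. On step economy the two should be about equal. The chosen plan is preferred because all its precursors are robust, crystalline aromatic compounds.

Key step: step 6

Remark on the chemistry: Piv = 2,2-dimethylpropanoyl; ring A is numbered from the carbonyl-bearing carbon C1 (C2 OH, C3 Cl, C4 OMe, C5 H, C6 OMe) and ring B from C1' (C2' CH3, C4' OH, C6' OMe).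

## Route

Step 1
Reactants: 1 3,5-dimethoxyphenol
Product: 2 2-chloro-3,5-dimethoxyphenol
Conditions: SO2Cl2 (1.0 equiv), CH2Cl2, −10 °C → 0 °C; crystallisation or chromatography
Reagents that add atoms: sulfuryl chloride, O=S(=O)(Cl)Cl
Why: Electrophilic aromatic chlorination of a strongly activated phenol; the two equivalent positions ortho to OH (each also para to an OMe) should be favoured over the single, more hindered position between the two OMe groups, and one equivalent of reagent at low temperature should limit dichlorination.

Step 2
Reactants: 3 4-hydroxy-2-methoxybenzoic acid
Product: 4 2-methoxy-4-(pivaloyloxy)benzoic acid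
Conditions: PivCl (1.1 equiv), NaOH (2.1 equiv), H2O/THF, 0 °C; then aq HCl to pH 2
Reagents that add atoms: pivaloyl chloride, CC(C)(C)C(=O)Cl
Why: Schotten–Baumann acylation; the phenoxide is far more nucleophilic than the carboxylate, any mixed anhydride is hydrolysed again before acidification, and the hindered aryl pivalate survives cold dilute base.

Step 3
Reactants: 4 2-methoxy-4-(pivaloyloxy)benzoic acid; 2 2-chloro-3,5-dimethoxyphenol
Product: 6 2-chloro-3,5-dimethoxyphenyl 2-methoxy-4-(pivaloyloxy)benzoate, via acid chloride 5 (not isolated)
Conditions: (COCl)2 (1.2 equiv), cat. DMF, CH2Cl2, 0 °C → rt; evaporate; then 2, Et3N (1.5 equiv), DMAP (0.1 equiv), CH2Cl2, 0 °C → rt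
Reagents that add atoms: oxalyl chloride, O=C(Cl)C(=O)Cl (supplies only the chlorine of 5, which leaves again on esterification)
Why: Acyl chloride formation by Vilsmeier-type activation, then DMAP-catalysed O-acylation of the phenol; the aryl pivalate and methyl ethers are inert to both operations, and the acid chloride overcomes the hindrance of the ortho-chloro phenol.

Step 4
Reactants: 6 2-chloro-3,5-dimethoxyphenyl 2-methoxy-4-(pivaloyloxy)benzoate
Product: 7 4-(3-chloro-2-hydroxy-4,6-dimethoxybenzoyl)-3-methoxyphenyl pivalate
Conditions: TiCl4 (2.5 equiv), ClCH2CH2Cl, 0 °C → 60 °C; then cold 1 M HCl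
Reagents that add atoms: none
Why: Lewis-acid Fries rearrangement; TiCl4 ionises the ester to an acylium ion (stabilised by its ortho-methoxy group) and a titanium phenoxide, which recombine at the only free ortho carbon of ring A because the other bears Cl, and the ortho product is held as a six-membered titanium chelate, which should favour it over attack at C5. TiCl4 is mild enough to leave the methyl ethers and the hindered pivalate intact.

Step 5
Reactants: 7 4-(3-chloro-2-hydroxy-4,6-dimethoxybenzoyl)-3-methoxyphenyl pivalate
Product: 8 2-chloro-3,5-dimethoxy-6-[2-methoxy-4-(pivaloyloxy)benzoyl]phenyl pivalate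
Conditions: PivCl (2 equiv), Et3N (3 equiv), DMAP (0.2 equiv), CH2Cl2, 0 °C → 40 °C
Reagents that add atoms: pivaloyl chloride, CC(C)(C)C(=O)Cl
Why: DMAP-catalysed O-acylation through the N-pivaloylpyridinium ion; the C2 phenol is acidified by the ortho chlorine and ortho aroyl group, so Et3N should break its hydrogen bond to the ketone and deliver the phenoxide, and no other nucleophilic site is present.

Step 6
Reactants: 8 2-chloro-3,5-dimethoxy-6-[2-methoxy-4-(pivaloyloxy)benzoyl]phenyl pivalate; 9 potassium methyltrifluoroborate
Product: 10 2-chloro-3,5-dimethoxy-6-[2-methoxy-6-methyl-4-(pivaloyloxy)benzoyl]phenyl pivalate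
Conditions: [Cp*IrCl2]2 (5 mol %), AgSbF6 (20 mol %), Ag2CO3 (2 equiv), 9 (3 equiv), ClCH2CH2Cl/(CF3)2CHOH, 100 °C, sealed tube
Reagents that add atoms: none
Why: Chloride abstraction by AgSbF6 should give a cationic Cp* complex of trivalent iridium that binds the ketone oxygen of 8; carbonate-assisted concerted metalation-deprotonation at C2'–H then gives a five-membered iridacycle (Ir, O, carbonyl C, C1', C2'). Methyl is transferred from the boron of 9 to iridium and C–C reductive elimination, probably eased by one-electron oxidation through the silver salt, forms the C2'–CH3 bond; Ag2CO3 returns the monovalent iridium to the trivalent state. The closest known reaction type is the Cp*-iridium- or Cp*-rhodium-catalysed ortho C–H methylation of aryl ketones and benzoic acids with methylboron reagents. No ring is closed in the product, since the iridacycle is only a transient intermediate, and no stereocentre is formed. The step needs site selectivity and mono-methylation: C2'–H is the only hydrogen ortho to the carbonyl on either ring, because C2 and C6 of ring A and C6' of ring B carry oxygen substituents, so a second ketone-directed methylation is impossible. The ketone offers a five-membered chelate, which should be preferred over the six-membered chelates open to the weakly basic pivalate carbonyl at C3'–H and C5'–H, and the ring A pivalate has no ortho hydrogen at all. Ring A, flanked by two ortho substituents, should stand roughly perpendicular to the carbonyl plane, leaving ring B free to become coplanar with C=O as cyclometalation requires. The aryl chloride, the methyl ethers and both pivalates should be inert to the cationic iridium catalyst and the silver salts.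

Step 7
Reactants: 10 2-chloro-3,5-dimethoxy-6-[2-methoxy-6-methyl-4-(pivaloyloxy)benzoyl]phenyl pivalate
Product: 11 (3-chloro-2-hydroxy-4,6-dimethoxyphenyl)(4-hydroxy-2-methoxy-6-methylphenyl)methanone
Conditions: NaOMe (4 equiv), MeOH/THF, 0 °C → rt; then 1 M HCl to pH 3
Reagents that add atoms: none
Why: Base-mediated methanolysis (Zemplén-type transesterification) of two aryl esters; methoxide attacks the pivaloyl carbonyls and releases the phenoxides, which are good leaving groups and inert afterwards, while the aryl chloride, methyl ethers and diaryl ketone do not react with NaOMe at room temperature.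

## Compound list

1 | 3,5-dimethoxyphenol | COc1cc(O)cc(OC)c1 | starting material
2 | 2-chloro-3,5-dimethoxyphenol | COc1cc(OC)c(Cl)c(O)c1 | intermediate
3 | 4-hydroxy-2-methoxybenzoic acid | COc1cc(O)ccc1C(=O)O | starting material
4 | 2-methoxy-4-(pivaloyloxy)benzoic acid | COc1cc(OC(=O)C(C)(C)C)ccc1C(=O)O | intermediate
5 | 2-methoxy-4-(pivaloyloxy)benzoyl chloride (not isolated) | COc1cc(OC(=O)C(C)(C)C)ccc1C(=O)Cl | intermediate
6 | 2-chloro-3,5-dimethoxyphenyl 2-methoxy-4-(pivaloyloxy)benzoate | COc1cc(OC)c(Cl)c(OC(=O)c2ccc(OC(=O)C(C)(C)C)cc2OC)c1 | intermediate
7 | 4-(3-chloro-2-hydroxy-4,6-dimethoxybenzoyl)-3-methoxyphenyl pivalate | COc1cc(OC)c(C(=O)c2ccc(OC(=O)C(C)(C)C)cc2OC)c(O)c1Cl | intermediate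
8 | 2-chloro-3,5-dimethoxy-6-[2-methoxy-4-(pivaloyloxy)benzoyl]phenyl pivalate | COc1cc(OC)c(C(=O)c2ccc(OC(=O)C(C)(C)C)cc2OC)c(OC(=O)C(C)(C)C)c1Cl | intermediate
9 | potassium methyltrifluoroborate | C[B-](F)(F)F.[K+] | starting material
10 | 2-chloro-3,5-dimethoxy-6-[2-methoxy-6-methyl-4-(pivaloyloxy)benzoyl]phenyl pivalate | COc1cc(OC)c(C(=O)c2c(C)cc(OC(=O)C(C)(C)C)cc2OC)c(OC(=O)C(C)(C)C)c1Cl | intermediate
11 | (3-chloro-2-hydroxy-4,6-dimethoxyphenyl)(4-hydroxy-2-methoxy-6-methylphenyl)methanone | COc1cc(OC)c(C(=O)c2c(C)cc(O)cc2OC)c(O)c1Cl | target

## Step count and least certain steps

Total step count: 7. Longest linear sequence: 6 steps (1 → 2 → 6 → 7 → 8 → 10 → 11, or equally 3 → 4 → 6 → 7 → 8 → 10 → 11).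

**Step 6 (key step).**
- Most likely failure: slow or absent cyclometalation, because the carbonyl of the tri-ortho-substituted ketone is shielded and ring B is pushed out of plane by its own C6' methoxy group. Unproductive consumption of 9 (protodeboronation, methyl homocoupling) would then win. Minor pivalate-directed methylation at C3' or C5' is a lesser risk.
- Fallback: the C–H methylation is moved to the uncrowded acid stage, where the carboxylate is the directing group and the reaction class is best established. It sets out from 4 and returns at 11.
- Acid 4 and 9 with [Cp*IrCl2]2 and Ag2CO3 in (CF3)2CHOH at 80 °C should give 2-methoxy-6-methyl-4-(pivaloyloxy)benzoic acid F1 by methylation of its only ortho C–H.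
- Oxalyl chloride with catalytic DMF converts F1 into 2-methoxy-6-methyl-4-(pivaloyloxy)benzoyl chloride F2.
- F2 acylates 2 (Et3N, DMAP) to give 2-chloro-3,5-dimethoxyphenyl 2-methoxy-6-methyl-4-(pivaloyloxy)benzoate F3.
- TiCl4-mediated Fries rearrangement, helped by the well-stabilised di-ortho-substituted acylium ion, should give 4-(3-chloro-2-hydroxy-4,6-dimethoxybenzoyl)-3-methoxy-5-methylphenyl pivalate F4.
- NaOMe in MeOH cleaves the single pivalate of F4 to give 11.

**Step 4.**
- Most likely failure: migration of the acyl group to C5 (para to the oxygen, between the methoxy groups) instead of C1, loss of the acylium ion back to 2, or Lewis-acid demethylation of the methoxy groups that end up next to the new carbonyl.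
- Fallback: the ketone is formed by directed ortho-metalation instead of acyl migration. It sets out from 2 and returns at 7.
- Chloromethyl methyl ether and iPr2NEt convert 2 into 2-chloro-1,5-dimethoxy-3-(methoxymethoxy)benzene F5.
- n-BuLi in THF at 0 °C should remove the hydrogen between the OMOM and OMe groups (the stronger cooperative pair) to give [3-chloro-4,6-dimethoxy-2-(methoxymethoxy)phenyl]lithium F6.
- F6 is added at −78 °C to a solution of 5 (made from 4 as in step 3) to give 4-[3-chloro-4,6-dimethoxy-2-(methoxymethoxy)benzoyl]-3-methoxyphenyl pivalate F7. Over-addition should be blocked by the crowding of the ketone.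
- Catalytic HCl in MeOH removes the MOM group to give 7.

**Step 1.**
- Most likely failure: chlorination between the two methoxy groups (para to OH) and over-chlorination, leaving an isomer mixture that is tedious to separate.
- Fallback: the chlorine is placed by directed ortho-metalation. It sets out from 1 and returns at 2.
- Chloromethyl methyl ether and iPr2NEt convert 1 into 1,3-dimethoxy-5-(methoxymethoxy)benzene F8.
- n-BuLi should lithiate one of the two equivalent positions between OMOM and OMe to give [2,4-dimethoxy-6-(methoxymethoxy)phenyl]lithium F9.
- Hexachloroethane chlorinates F9 to give 2-chloro-1,5-dimethoxy-3-(methoxymethoxy)benzene F5, the same compound as in the fallback to step 4.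
- Catalytic HCl in MeOH releases 2. If the step 4 fallback is also in use, F5 is carried on directly.

**Step 5.**
- Most likely failure: incomplete acylation, because the C2 hydroxyl is flanked by Cl and the aroyl group, is hydrogen-bonded to the ketone, and must accept a bulky acyl group.
- Fallback: a smaller acyl group is used on ring A. It sets out from 7 and returns at 11.
- Acetic anhydride, pyridine and DMAP should give 2-chloro-3,5-dimethoxy-6-[2-methoxy-4-(pivaloyloxy)benzoyl]phenyl acetate F10.
- F10 is methylated with 9 under the conditions of step 6 to give 2-chloro-3,5-dimethoxy-6-[2-methoxy-6-methyl-4-(pivaloyloxy)benzoyl]phenyl acetate F11.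
- NaOMe in MeOH removes both ester groups of F11 to give 11. This also eases the final deprotection, since the acetate is cleaved more readily than the hindered ring A pivalate.

## Further compounds

F1 | step 6 | 2-methoxy-6-methyl-4-(pivaloyloxy)benzoic acid | COc1cc(OC(=O)C(C)(C)C)cc(C)c1C(=O)O
F2 | step 6 | 2-methoxy-6-methyl-4-(pivaloyloxy)benzoyl chloride | COc1cc(OC(=O)C(C)(C)C)cc(C)c1C(=O)Cl
F3 | step 6 | 2-chloro-3,5-dimethoxyphenyl 2-methoxy-6-methyl-4-(pivaloyloxy)benzoate | COc1cc(OC)c(Cl)c(OC(=O)c2c(C)cc(OC(=O)C(C)(C)C)cc2OC)c1
F4 | step 6 | 4-(3-chloro-2-hydroxy-4,6-dimethoxybenzoyl)-3-methoxy-5-methylphenyl pivalate | COc1cc(OC)c(C(=O)c2c(C)cc(OC(=O)C(C)(C)C)cc2OC)c(O)c1Cl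
F5 | step 4 | 2-chloro-1,5-dimethoxy-3-(methoxymethoxy)benzene | COCOc1cc(OC)cc(OC)c1Cl
F6 | step 4 | [3-chloro-4,6-dimethoxy-2-(methoxymethoxy)phenyl]lithium | [Li]c1c(OC)cc(OC)c(Cl)c1OCOC
F7 | step 4 | 4-[3-chloro-4,6-dimethoxy-2-(methoxymethoxy)benzoyl]-3-methoxyphenyl pivalate | COCOc1c(Cl)c(OC)cc(OC)c1C(=O)c1ccc(OC(=O)C(C)(C)C)cc1OC
F8 | step 1 | 1,3-dimethoxy-5-(methoxymethoxy)benzene | COCOc1cc(OC)cc(OC)c1
F9 | step 1 | [2,4-dimethoxy-6-(methoxymethoxy)phenyl]lithium | [Li]c1c(OC)cc(OC)cc1OCOC
F10 | step 5 | 2-chloro-3,5-dimethoxy-6-[2-methoxy-4-(pivaloyloxy)benzoyl]phenyl acetate | COc1cc(OC)c(C(=O)c2ccc(OC(=O)C(C)(C)C)cc2OC)c(OC(C)=O)c1Cl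
F11 | step 5 | 2-chloro-3,5-dimethoxy-6-[2-methoxy-6-methyl-4-(pivaloyloxy)benzoyl]phenyl acetate | COc1cc(OC)c(C(=O)c2c(C)cc(OC(=O)C(C)(C)C)cc2OC)c(OC(C)=O)c1Cl
A1 | alternative 1 | 6-({[tert-butyl(dimethyl)silyl]oxy}[2-methoxy-4-(methoxymethoxy)-6-methylphenyl]methyl)-2-chloro-3,5-dimethoxyphenol (racemic) | COc1cc(OC)c(C(O[Si](C)(C)C(C)(C)C)c2c(C)cc(OCOC)cc2OC)c(O)c1Cl
A2 | alternative 1 | 4-chloro-3-methoxycyclobut-2-en-1-one (racemic) | COC1=CC(=O)C1Cl
A3 | alternative 1 | tert-butyl({3-methoxy-1-[2-methoxy-4-(methoxymethoxy)-6-methylphenyl]prop-2-yn-1-yl}oxy)dimethylsilane (racemic) | COC#CC(O[Si](C)(C)C(C)(C)C)c1c(C)cc(OCOC)cc1OC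
A4 | alternative 2 | [4-(benzyloxy)-2-methoxy-6-methylphenyl](2,4,6-trihydroxyphenyl)methanone | O=C(c1c(O)cc(O)cc1O)c1c(C)cc(OCc2ccccc2)cc1OC
A5 | alternative 2 | methyl 7-[4-(benzyloxy)-2-methoxy-6-methylphenyl]-3,5,7-trioxoheptanoate | COC(=O)CC(=O)CC(=O)CC(=O)c1c(C)cc(OCc2ccccc2)cc1OC
A6 | alternative 3 | [3-chloro-4,6-dimethoxy-2-(methoxymethoxy)phenyl](4-hydroxy-2-methoxy-6-methylphenyl)methanone | COc1cc(OC)c(C(=O)c2c(C)cc(O)cc2OC)c(OCOC)c1Cl
A7 | alternative 3 | 1-[3-chloro-4,6-dimethoxy-2-(methoxymethoxy)phenyl]but-2-yn-1-one | CC#CC(=O)c1c(OC)cc(OC)c(Cl)c1OCOC
A8 | alternative 3 | 1,1-dimethoxy-3-(trimethylsilyloxy)buta-1,3-diene | C=C(O[Si](C)(C)C)C=C(OC)OC
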